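**Retrosynthetic overview**

1. Target: all-E (3S,4S,3′S,4′S)-7,8-didehydro-β,β-carotene-3,4,3′,4′-tetrol (carotenoid locants; ring A = cyclohexene on the alkyne, ring B = cyclohexene on the E-alkene). Last events: fluoride desilylation of ring B and hydroxyl-directed reduction of a ring A C4 ketone.
2. Key disconnection C6–C7: the lithium acetylide of the complete C31 polyenyne (ring B plus chain, terminal C8≡C7–H) adds to the C6 carbonyl of a C9 bicyclic enone acetonide. Acid then transposes the carbonyl, so that C6–C7, the tetrasubstituted C5=C6, C4=O and the free C3–OH arise in one operation from a four-step ring piece.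
3. Enabling feature: in ring A the alkyne-bearing C6 is vinylogous to the C4 oxygen through C5=C6 and is flanked by the quaternary C1. C6 can therefore be a carbonyl masked as the vinylogous ester O–C4=C5–C6=O, which can only suffer 1,2-addition; C7–H is the only acidic site of the polyenyne.
4. C31 polyenyne: two Wittig olefinations (C11=C12, then C11′=C12′) from a C6 enynyl phosphonium salt, the C10 trienedial and the ring B C15 phosphonium salt. The ring B C15 unit comes from the same enone acetonide by alkynylation, trans-hydroalumination, the same transposition and the same directed reduction.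
5. No ring is formed: both six-membered rings come from ketoisophorone (ring B elaborated first, ring A attached last). C3/C3′ come from one asymmetric transfer hydrogenation, C4/C4′ from the two directed reductions.

Key step: step 16

Assumption: ketoisophorone, (E)-3-methylpent-2-en-4-yn-1-ol and (2E,4E,6E)-2,7-dimethylocta-2,4,6-trienedial are taken as commercial; all polyene steps are run under inert gas with exclusion of light, and the final tetrol is never exposed to acid because its allylic C4/C4′ hydroxyls ionize readily.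

**Route**

Step 1
Reactants: 1 ketoisophorone (2,6,6-trimethylcyclohex-2-ene-1,4-dione)
Product: 2 1,3,3-trimethyl-7-oxabicyclo[4.1.0]heptane-2,5-dione (racemic)
Conditions: 30% H2O2, NaOH (cat.), MeOH/H2O, 0 °C
Reagents that add atoms: hydrogen peroxide, OO
Why: Weitz–Scheffer nucleophilic epoxidation of the electron-poor enedione double bond; the stereocentres formed are erased in step 2.

Step 2
Reactants: 2 1,3,3-trimethyl-7-oxabicyclo[4.1.0]heptane-2,5-dione
Product: 3 2-hydroxy-3,5,5-trimethylcyclohex-2-ene-1,4-dione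
Conditions: aq NaOH (1.1 equiv), MeOH, 0 °C → rt, N2; then aq HCl
Reagents that add atoms: none
Why: base-mediated isomerization of an α,β-epoxy ketone to its diosphenol (epoxy ketone to 2-hydroxy-enone rearrangement), both enantiomers of 2 converging on the same achiral enol.

Step 3
Reactants: 3 2-hydroxy-3,5,5-trimethylcyclohex-2-ene-1,4-dione
Product: 4 (4S)-3,4-dihydroxy-2,6,6-trimethylcyclohex-2-en-1-one
Conditions: RuCl(p-cymene)[(S,S)-TsDPEN] (1 mol %), HCO2H/Et3N (5:2), CH2Cl2, rt
Reagents that add atoms: none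
Why: Noyori asymmetric transfer hydrogenation should reduce only the unhindered C1 carbonyl (the other carbonyl is a vinylogous-acid carbonyl next to the quaternary carbon) and, with the enol π-arm in the place of the aryl group of the usual model, the (S,S)-catalyst should give the (S)-carbinol that becomes C3 and C3′.

Step 4
Reactants: 4 (4S)-3,4-dihydroxy-2,6,6-trimethylcyclohex-2-en-1-one
Product: 5 (7aS)-2,2,4,6,6-pentamethyl-7,7a-dihydro-6H-1,3-benzodioxol-5-one
Conditions: 2-methoxypropene, PPTS (cat.), acetone, 0 °C → rt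
Reagents that add atoms: 2-methoxypropene, COC(C)=C
Why: acid-catalysed ketalization in which only the enol hydroxyl and the adjacent secondary hydroxyl can close a five-membered dioxolane, which locks the vinylogous ester with its carbonyl at the hindered carbon and leaves the stereocentre untouched.

Step 5
Reactants: 6 (E)-3-methylpent-2-en-4-yn-1-ol; 5 (7aS)-2,2,4,6,6-pentamethyl-7,7a-dihydro-6H-1,3-benzodioxol-5-one
Product: 8 (7aS)-5-[(3E)-5-hydroxy-3-methylpent-3-en-1-yn-1-yl]-2,2,4,6,6-pentamethyl-5,6,7,7a-tetrahydro-1,3-benzodioxol-5-ol (mixture of C5 epimers), via dilithiated enynol 7 (not isolated)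
Conditions: 6, n-BuLi (2.05 equiv), THF, −78 → 0 °C; then 5, −78 → 0 °C; H2O quench, work-up at pH ≥ 7
Reagents that add atoms: none
Why: 1,2-addition of a lithium acetylide to the vinylogous ester carbonyl, which has no α-hydrogen on its quaternary side; the new carbinol centre forms without control and is erased in step 6.

Step 6
Reactants: 8 (7aS)-5-[(3E)-5-hydroxy-3-methylpent-3-en-1-yn-1-yl]-2,2,4,6,6-pentamethyl-5,6,7,7a-tetrahydro-1,3-benzodioxol-5-ol
Product: 10 (6S)-6-hydroxy-3-[(1E,3E)-5-hydroxy-3-methylpenta-1,3-dien-1-yl]-2,4,4-trimethylcyclohex-2-en-1-one, via dienyl carbinol 9 (not isolated)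
Conditions: NaAlH2(OCH2CH2OCH3)2 (3 equiv), THF, 0 °C → rt; then cold 0.5 M aq H2SO4, 0 °C
Reagents that add atoms: water, O (supplies the ring carbonyl oxygen)
Why: alkoxide-directed trans-hydroalumination of the propargylic alcohol fixes the E ring–CH=CH bond (Al and H add anti), and the acidic quench effects the Stork–Danheiser transposition with loss of acetone, leaving the carbinol stereocentre untouched.

Step 7
Reactants: 10 (6S)-6-hydroxy-3-[(1E,3E)-5-hydroxy-3-methylpenta-1,3-dien-1-yl]-2,4,4-trimethylcyclohex-2-en-1-one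
Product: 11 (1S,2S)-4-[(1E,3E)-5-hydroxy-3-methylpenta-1,3-dien-1-yl]-3,5,5-trimethylcyclohex-3-ene-1,2-diol
Conditions: Me4NBH(OAc)3 (5 equiv), MeCN/AcOH, −30 → 0 °C; aq NaHCO3
Reagents that add atoms: none
Why: hydroxyl-directed (Saksena–Evans-type) reduction, in which the neighbouring hydroxyl binds boron and delivers hydride to the carbonyl face syn to its own C–O bond, so the new hydroxyl should end up trans (4′S); axial attack on the half-chair favours the same face.

Step 8
Reactants: 11 (1S,2S)-4-[(1E,3E)-5-hydroxy-3-methylpenta-1,3-dien-1-yl]-3,5,5-trimethylcyclohex-3-ene-1,2-diol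
Product: 12 tris(tert-butyldimethylsilyl) ether of 11
Conditions: TBSOTf (3.6 equiv), 2,6-lutidine, CH2Cl2, −78 → 0 °C
Reagents that add atoms: tert-butyldimethylsilyl trifluoromethanesulfonate, CC(C)(C)[Si](C)(C)OS(=O)(=O)C(F)(F)F
Why: silyl triflate with a hindered base silylates all three hydroxyls, including the hindered allylic one, under non-acidic conditions.

Step 9
Reactants: 12 tris(tert-butyldimethylsilyl) ether of 11
Product: 13 (2E,4E)-5-[(3S,4S)-3,4-bis(tert-butyldimethylsilyloxy)-2,6,6-trimethylcyclohex-1-en-1-yl]-3-methylpenta-2,4-dien-1-ol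
Conditions: HF·pyridine, pyridine, THF, 0 °C
Reagents that add atoms: none
Why: buffered fluoride cleaves the unhindered primary silyl ether much faster than the two secondary ones (selective desilylation by steric rate difference).

Step 10
Reactants: 13 (2E,4E)-5-[(3S,4S)-3,4-bis(tert-butyldimethylsilyloxy)-2,6,6-trimethylcyclohex-1-en-1-yl]-3-methylpenta-2,4-dien-1-ol
Product: 14 (2E,4E)-5-[(3S,4S)-3,4-bis(tert-butyldimethylsilyloxy)-2,6,6-trimethylcyclohex-1-en-1-yl]-3-methylpenta-2,4-dienyl bromide
Conditions: CBr4, PPh3, 2,6-lutidine, CH2Cl2, −20 °C; used crude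
Reagents that add atoms: carbon tetrabromide, BrC(Br)(Br)Br
Why: Appel bromination converts the primary allylic alcohol to the bromide under neutral conditions that should not ionize the allylic ring silyl ether.

Step 11
Reactants: 14 (2E,4E)-5-[(3S,4S)-3,4-bis(tert-butyldimethylsilyloxy)-2,6,6-trimethylcyclohex-1-en-1-yl]-3-methylpenta-2,4-dienyl bromide
Product: 15 [(2E,4E)-5-[(3S,4S)-3,4-bis(tert-butyldimethylsilyloxy)-2,6,6-trimethylcyclohex-1-en-1-yl]-3-methylpenta-2,4-dien-1-yl]triphenylphosphonium bromide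
Conditions: PPh3, EtOAc, rt; crystallization
Reagents that add atoms: triphenylphosphine, c1ccc(cc1)P(c1ccccc1)c1ccccc1
Why: SN2 quaternization of triphenylphosphine by the primary allylic bromide, with crystallization expected to enrich the all-E salt.

Step 12
Reactants: 6 (E)-3-methylpent-2-en-4-yn-1-ol
Product: 16 (E)-5-bromo-3-methylpent-3-en-1-yne
Conditions: PBr3 (0.4 equiv), pyridine (cat.), Et2O, 0 °C
Reagents that add atoms: phosphorus tribromide, BrP(Br)Br
Why: PBr3 substitution of a primary allylic alcohol, expected to keep the E geometry of the trisubstituted double bond.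

Step 13
Reactants: 16 (E)-5-bromo-3-methylpent-3-en-1-yne
Product: 17 [(2E)-3-methylpent-2-en-4-yn-1-yl]triphenylphosphonium bromide
Conditions: PPh3, toluene, rt
Reagents that add atoms: triphenylphosphine, c1ccc(cc1)P(c1ccccc1)c1ccccc1
Why: SN2 quaternization of triphenylphosphine by the allylic bromide.

Step 14
Reactants: 17 [(2E)-3-methylpent-2-en-4-yn-1-yl]triphenylphosphonium bromide; 18 (2E,4E,6E)-2,7-dimethylocta-2,4,6-trienedial
Product: 21 (2E,4E,6E,8E,10E)-2,7,11-trimethyltrideca-2,4,6,8,10-pentaen-12-ynal, via ylide 19 (not isolated), via 8Z isomer 20 (not isolated)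
Conditions: 18 (2.5 equiv), NaOMe (1.05 equiv), CH2Cl2/MeOH, 0 °C → rt, slow addition of 17; then heptane, 90 °C, N2, dark
Reagents that add atoms: none
Why: Wittig olefination in which excess dialdehyde favours mono-olefination and methoxide deprotonates only the phosphonium α-carbon (the alkyne C–H is far less acidic); the hindered Z isomer at the new bond should isomerize thermally to E.

Step 15
Reactants: 15 ring B C15 phosphonium bromide; 21 (2E,4E,6E,8E,10E)-2,7,11-trimethyltrideca-2,4,6,8,10-pentaen-12-ynal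
Product: 24 all-E C31 polyenyne (ring B 3′S,4′S bis-silyl ether joined through the heptaene chain to the terminal alkyne C8≡C7–H), via ylide 22 (not isolated), via 11′Z isomer 23 (not isolated)
Conditions: NaOMe (1.1 equiv), CH2Cl2/MeOH, 0 °C → rt; then heptane, reflux, N2, dark; crystallization
Reagents that add atoms: none
Why: Wittig olefination of the polyenal, followed by thermal isomerization of the sterically hindered Z isomer at C11′=C12′ to the all-E polyene.

Step 16
Reactants: 24 all-E C31 polyenyne; 5 (7aS)-2,2,4,6,6-pentamethyl-7,7a-dihydro-6H-1,3-benzodioxol-5-one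
Product: 27 (3S,3′S,4′S)-3-hydroxy-3′,4′-bis(tert-butyldimethylsilyloxy)-7,8-didehydro-β,β-caroten-4-one, via lithium acetylide 25 (not isolated), via tertiary carbinol 26 (not isolated)
Conditions: 24, LiN(iPr)2 (1.05 equiv), THF, −78 °C; 5 (1.5 equiv), −78 → 0 °C; then 0.5 M aq H2SO4 to pH 2–3, 0 °C, 30 min; aq NaHCO3; N2, dark
Reagents that add atoms: water, O (supplies the C4 carbonyl oxygen)
Why: LiN(iPr)2 removes only the acetylenic C7–H of 24, and the lithium acetylide 25 adds 1,2 to the C6 carbonyl of 5, the only electrophilic site, because C1 is quaternary and the other flank is the enol-ether carbon C5; on acidification the tertiary carbinol 26 ionizes to an alkoxy-stabilized allyl (oxocarbenium) cation, water is captured at the oxygen-bearing C4 and the hemiketal ejects acetone, so that the C6–C7 bond, the tetrasubstituted C5=C6 double bond conjugated to the alkyne, the C4 carbonyl and the free (3S)-hydroxyl all appear in one operation. The closest known reaction type is the Stork–Danheiser 1,2-addition and acid transposition of 3-alkoxy-enones, which is established for acetylides on cyclohexenone vinylogous esters. No ring is closed. No lasting stereocentre is created: the carbinol centre at C6 forms as a mixture and is erased on dehydration, while C3 is carried unchanged from 5, since the acetylide is too weak a base for the γ-hydrogen and the collapse does not break the C3–O bond. The step needs 1,2-addition rather than γ-deprotonation, water capture at C4 rather than along the polyene, and survival of the ring B silyl ethers; these are secured by the oxygen stabilization at C4, the short cold exposure to dilute non-nucleophilic acid, and the acid stability of secondary tert-butyldimethylsilyl ethers.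

Step 17
Reactants: 27 (3S,3′S,4′S)-3-hydroxy-3′,4′-bis(tert-butyldimethylsilyloxy)-7,8-didehydro-β,β-caroten-4-one
Product: 28 (3S,4S,3′S,4′S)-3′,4′-bis(tert-butyldimethylsilyloxy)-7,8-didehydro-β,β-carotene-3,4-diol
Conditions: Me4NBH(OAc)3 (5 equiv), MeCN/THF, AcOH (5 equiv), −30 → 0 °C; aq NaHCO3; N2, dark
Reagents that add atoms: none
Why: the hydroxyl-directed (Saksena–Evans-type) reduction rehearsed in step 7: the C3–OH delivers hydride to the C4 carbonyl face syn to the C3–O bond, which should give the trans (4S) alcohol, and the silyl ethers of ring B cannot direct or react.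

Step 18
Reactants: 28 (3S,4S,3′S,4′S)-3′,4′-bis(tert-butyldimethylsilyloxy)-7,8-didehydro-β,β-carotene-3,4-diol
Product: 29 (3S,4S,3′S,4′S)-7,8-didehydro-β,β-carotene-3,4,3′,4′-tetrol (all-E)
Conditions: Bu4NF (6 equiv), THF, 0 °C → rt, N2, dark; crystallization
Reagents that add atoms: none
Why: fluoride-driven desilylation under non-acidic conditions, which removes both silyl ethers without ionizing the allylic C4 and C4′ hydroxyls or touching any stereocentre.

**Compound list**

1 | ketoisophorone (2,6,6-trimethylcyclohex-2-ene-1,4-dione) | CC1=CC(=O)CC(C)(C)C1=O | starting material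
2 | 1,3,3-trimethyl-7-oxabicyclo[4.1.0]heptane-2,5-dione (racemic) | CC12OC1C(=O)CC(C)(C)C2=O | intermediate
3 | 2-hydroxy-3,5,5-trimethylcyclohex-2-ene-1,4-dione | CC1=C(O)C(=O)CC(C)(C)C1=O | intermediate
4 | (4S)-3,4-dihydroxy-2,6,6-trimethylcyclohex-2-en-1-one | CC1=C(O)[C@@H](O)CC(C)(C)C1=O | intermediate
5 | (7aS)-2,2,4,6,6-pentamethyl-7,7a-dihydro-6H-1,3-benzodioxol-5-one | CC1=C2OC(C)(C)O[C@H]2CC(C)(C)C1=O | intermediate
6 | (E)-3-methylpent-2-en-4-yn-1-ol | C#C/C(C)=C/CO | starting material
7 | dilithiated 6 (lithium alkoxide and lithium acetylide) | [Li]C#C/C(C)=C/CO[Li] | intermediate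
8 | (7aS)-5-[(3E)-5-hydroxy-3-methylpent-3-en-1-yn-1-yl]-2,2,4,6,6-pentamethyl-5,6,7,7a-tetrahydro-1,3-benzodioxol-5-ol (C5 epimers) | CC1=C2OC(C)(C)O[C@H]2CC(C)(C)C1(O)C#C/C(C)=C/CO | intermediate
9 | (7aS)-5-[(1E,3E)-5-hydroxy-3-methylpenta-1,3-dien-1-yl]-2,2,4,6,6-pentamethyl-5,6,7,7a-tetrahydro-1,3-benzodioxol-5-ol (C5 epimers, formed as its aluminate) | CC1=C2OC(C)(C)O[C@H]2CC(C)(C)C1(O)/C=C/C(C)=C/CO | intermediate
10 | (6S)-6-hydroxy-3-[(1E,3E)-5-hydroxy-3-methylpenta-1,3-dien-1-yl]-2,4,4-trimethylcyclohex-2-en-1-one | CC1=C(/C=C/C(C)=C/CO)C(C)(C)C[C@H](O)C1=O | intermediate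
11 | (1S,2S)-4-[(1E,3E)-5-hydroxy-3-methylpenta-1,3-dien-1-yl]-3,5,5-trimethylcyclohex-3-ene-1,2-diol | CC1=C(/C=C/C(C)=C/CO)C(C)(C)C[C@H](O)[C@H]1O | intermediate
12 | tris(tert-butyldimethylsilyl) ether of 11 | CC1=C(/C=C/C(C)=C/CO[Si](C)(C)C(C)(C)C)C(C)(C)C[C@H](O[Si](C)(C)C(C)(C)C)[C@H]1O[Si](C)(C)C(C)(C)C | intermediate
13 | (2E,4E)-5-[(3S,4S)-3,4-bis(tert-butyldimethylsilyloxy)-2,6,6-trimethylcyclohex-1-en-1-yl]-3-methylpenta-2,4-dien-1-ol | CC1=C(/C=C/C(C)=C/CO)C(C)(C)C[C@H](O[Si](C)(C)C(C)(C)C)[C@H]1O[Si](C)(C)C(C)(C)C | intermediate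
14 | (2E,4E)-5-[(3S,4S)-3,4-bis(tert-butyldimethylsilyloxy)-2,6,6-trimethylcyclohex-1-en-1-yl]-3-methylpenta-2,4-dienyl bromide | CC1=C(/C=C/C(C)=C/CBr)C(C)(C)C[C@H](O[Si](C)(C)C(C)(C)C)[C@H]1O[Si](C)(C)C(C)(C)C | intermediate
15 | ring B C15 salt: [(2E,4E)-5-[(3S,4S)-3,4-bis(tert-butyldimethylsilyloxy)-2,6,6-trimethylcyclohex-1-en-1-yl]-3-methylpenta-2,4-dien-1-yl]triphenylphosphonium bromide | CC1=C(/C=C/C(C)=C/C[P+](c2ccccc2)(c2ccccc2)c2ccccc2)C(C)(C)C[C@H](O[Si](C)(C)C(C)(C)C)[C@H]1O[Si](C)(C)C(C)(C)C.[Br-] | intermediate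
16 | (E)-5-bromo-3-methylpent-3-en-1-yne | C#C/C(C)=C/CBr | intermediate
17 | [(2E)-3-methylpent-2-en-4-yn-1-yl]triphenylphosphonium bromide | C#C/C(C)=C/C[P+](c1ccccc1)(c1ccccc1)c1ccccc1.[Br-] | intermediate
18 | (2E,4E,6E)-2,7-dimethylocta-2,4,6-trienedial | O=C/C(C)=C/C=C/C=C(C)/C=O | starting material
19 | ylide of 17 | C#C/C(C)=C/C=P(c1ccccc1)(c1ccccc1)c1ccccc1 | intermediate
20 | 8Z isomer of 21 | C#C/C(C)=C/C=C\C(C)=C\C=C\C=C(C)\C=O | intermediate
21 | (2E,4E,6E,8E,10E)-2,7,11-trimethyltrideca-2,4,6,8,10-pentaen-12-ynal | C#C/C(C)=C/C=C/C(C)=C/C=C/C=C(C)/C=O | intermediate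
22 | ylide of 15 | CC1=C(/C=C/C(C)=C/C=P(c2ccccc2)(c2ccccc2)c2ccccc2)C(C)(C)C[C@H](O[Si](C)(C)C(C)(C)C)[C@H]1O[Si](C)(C)C(C)(C)C | intermediate
23 | 11′Z isomer of 24 | C#C/C(C)=C/C=C/C(C)=C/C=C/C=C(C)/C=C\C=C(C)\C=C\C1=C(C)[C@H](O[Si](C)(C)C(C)(C)C)[C@@H](O[Si](C)(C)C(C)(C)C)CC1(C)C | intermediate
24 | all-E C31 polyenyne: (3′S,4′S)-3′,4′-bis(tert-butyldimethylsilyloxy)-7,8-didehydro-7-apo-β-carotene skeleton (ring B, heptaene chain, terminal C8≡C7–H) | C#C/C(C)=C/C=C/C(C)=C/C=C/C=C(C)/C=C/C=C(C)/C=C/C1=C(C)[C@H](O[Si](C)(C)C(C)(C)C)[C@@H](O[Si](C)(C)C(C)(C)C)CC1(C)C | intermediate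
25 | lithium acetylide of 24 | [Li]C#C/C(C)=C/C=C/C(C)=C/C=C/C=C(C)/C=C/C=C(C)/C=C/C1=C(C)[C@H](O[Si](C)(C)C(C)(C)C)[C@@H](O[Si](C)(C)C(C)(C)C)CC1(C)C | intermediate
26 | tertiary propargylic carbinol from 25 and 5 (C6 epimers, formed as its lithium alkoxide) | CC1=C2OC(C)(C)O[C@H]2CC(C)(C)C1(O)C#C/C(C)=C/C=C/C(C)=C/C=C/C=C(C)/C=C/C=C(C)/C=C/C1=C(C)[C@H](O[Si](C)(C)C(C)(C)C)[C@@H](O[Si](C)(C)C(C)(C)C)CC1(C)C | intermediate
27 | (3S,3′S,4′S)-3-hydroxy-3′,4′-bis(tert-butyldimethylsilyloxy)-7,8-didehydro-β,β-caroten-4-one | CC1=C(C#C/C(C)=C/C=C/C(C)=C/C=C/C=C(C)/C=C/C=C(C)/C=C/C2=C(C)[C@H](O[Si](C)(C)C(C)(C)C)[C@@H](O[Si](C)(C)C(C)(C)C)CC2(C)C)C(C)(C)C[C@H](O)C1=O | intermediate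
28 | (3S,4S,3′S,4′S)-3′,4′-bis(tert-butyldimethylsilyloxy)-7,8-didehydro-β,β-carotene-3,4-diol | CC1=C(C#C/C(C)=C/C=C/C(C)=C/C=C/C=C(C)/C=C/C=C(C)/C=C/C2=C(C)[C@H](O[Si](C)(C)C(C)(C)C)[C@@H](O[Si](C)(C)C(C)(C)C)CC2(C)C)C(C)(C)C[C@H](O)[C@H]1O | intermediate
29 | (3S,4S,3′S,4′S)-7,8-didehydro-β,β-carotene-3,4,3′,4′-tetrol (all-E) | CC1=C(C#C/C(C)=C/C=C/C(C)=C/C=C/C=C(C)/C=C/C=C(C)/C=C/C2=C(C)[C@H](O)[C@@H](O)CC2(C)C)C(C)(C)C[C@H](O)[C@H]1O | target

**Step count and risks**

Total: 18 steps. Longest linear sequence: 15 steps (steps 1–11, then 15–18, from ketoisophorone).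

Steps most likely to fail:

Step 16. The bulky polyenyl acetylide may add incompletely to the hindered C6 carbonyl, or the acidic collapse may ionize the allylic C4′ silyl ether of ring B and degrade the long polyene. The fallback forms the C6–C7 bond on the shorter polyenyne, before ring B and its acid-labile allylic ether are present, and completes the C40 skeleton by olefination instead. It sets out from 21, which is protected with trimethyl orthoformate and PPTS in methanol as the dimethyl acetal F1. Deprotonation of F1 with LiN(iPr)2, addition to 5 and the same dilute acid quench should unveil the aldehyde and effect the transposition at once, giving the C25 keto aldehyde F2. Wittig olefination of F2 with the ylide 22 generated from 15 (NaOMe, CH2Cl2/MeOH, then thermal isomerization) returns to the route at 27.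

Step 17. Facial selectivity of hydride delivery may be poor, or the deactivated polyenone may react sluggishly so that the allylic product ionizes during prolonged contact with acetic acid. The fallback replaces substrate direction by reagent control and sets out from 27. Silylation (TBSCl, imidazole, DMF) gives the tris-silyl ketone F3. Corey–Bakshi–Shibata reduction ((S)-2-methyl-CBS-oxazaborolidine, catecholborane, toluene, −78 °C; catalyst enantiomer chosen on the usual model with the C5=C6 enyne arm as the large group) should give the (4S)-alcohol F4. Desilylation with Bu4NF as in step 18 gives 29 directly, bypassing 28.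

Step 3. Enantioselectivity may be insufficient, or conjugate reduction of the enolized diketone may compete. The fallback replaces asymmetric catalysis by kinetic resolution and sets out from 3. Reduction with NaBH4 in MeOH at 0 °C gives the racemic diol F5. Lipase-catalysed acylation (immobilized Candida antarctica lipase B, vinyl acetate, tert-butyl methyl ether, 30 °C, stopped near half conversion) should convert the (R)-enantiomer to the acetate F6 and leave the (S)-alcohol, which after chromatographic separation is compound 4.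

**Further compounds**

F1 | step 16 | (3E,5E,7E,9E,11E)-13,13-dimethoxy-3,7,12-trimethyltrideca-3,5,7,9,11-pentaen-1-yne | C#C/C(C)=C/C=C/C(C)=C/C=C/C=C(C)/C(OC)OC
F2 | step 16 | (2E,4E,6E,8E,10E)-13-[(4S)-4-hydroxy-2,6,6-trimethyl-3-oxocyclohex-1-en-1-yl]-2,7,11-trimethyltrideca-2,4,6,8,10-pentaen-12-ynal | CC1=C(C#C/C(C)=C/C=C/C(C)=C/C=C/C=C(C)/C=O)C(C)(C)C[C@H](O)C1=O
F3 | step 17 | (3S,3′S,4′S)-3,3′,4′-tris(tert-butyldimethylsilyloxy)-7,8-didehydro-β,β-caroten-4-one | CC1=C(C#C/C(C)=C/C=C/C(C)=C/C=C/C=C(C)/C=C/C=C(C)/C=C/C2=C(C)[C@H](O[Si](C)(C)C(C)(C)C)[C@@H](O[Si](C)(C)C(C)(C)C)CC2(C)C)C(C)(C)C[C@H](O[Si](C)(C)C(C)(C)C)C1=O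
F4 | step 17 | (3S,4S,3′S,4′S)-3,3′,4′-tris(tert-butyldimethylsilyloxy)-7,8-didehydro-β,β-caroten-4-ol | CC1=C(C#C/C(C)=C/C=C/C(C)=C/C=C/C=C(C)/C=C/C=C(C)/C=C/C2=C(C)[C@H](O[Si](C)(C)C(C)(C)C)[C@@H](O[Si](C)(C)C(C)(C)C)CC2(C)C)C(C)(C)C[C@H](O[Si](C)(C)C(C)(C)C)[C@H]1O
F5 | step 3 | racemic 3,4-dihydroxy-2,6,6-trimethylcyclohex-2-en-1-one | CC1=C(O)C(O)CC(C)(C)C1=O
F6 | step 3 | (1R)-2-hydroxy-3,5,5-trimethyl-4-oxocyclohex-2-en-1-yl acetate | CC1=C(O)[C@H](OC(C)=O)CC(C)(C)C1=O
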